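(The earlier runs and the new flask were generated by integration on assumed constants.)

Hours are the trap in these flasks: elm and ash both run 2.0 h, yet the clock does not say how much of that time counted. The thing to count is turnovers, the natural logarithm of charged over unturned starting material.

| setting | west | north | east | north-east | alder | ash | oak | elm | birch |
|---|---|---|---|---|---|---|---|---|---|
| starting material | 0.10 M | 0.067 M | 0.15 M | 0.10 M | 0.10 M | 0.10 M (fed, over 8.0 min) | 0.10 M (fed, over 80 min) | 0.10 M | 0.10 M |
| reagent | 0.095 M | 0.095 M | 0.095 M | 0.095 M | 0.0950 M | 0.0950 M | 0.0950 M | 0.0950 M | 0.0950 M |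
| second substrate | 0.10 M | 0.10 M | 0.10 M | 0.20 M | 0.100 M | 0.100 M | 0.100 M | 0.100 M | 0.100 M |
| third substrate | 0.20 M | 0.20 M | 0.20 M | 0.20 M | 0.200 M (fed, over 80 min) | 0.200 M | 0.200 M | 0.200 M | 0.200 M (fed, over 80 min) |
| temperature | 75 °C | 90 °C | 75 °C | 90 °C | 90 °C | 90 °C | 90 °C |  |  |
| remark | run made earlier | run made earlier | run made earlier | run made earlier | all else is in the flask from the start; the feed brings no volume worth counting | all else is in the flask from the start; the feed brings no volume worth counting | all else is in the flask from the start; the feed brings no volume worth counting | everything together at the start at 70 °C, warmed to 90 °C at 80 min | the addition at 70 °C, then warmed to 90 °C; the feed brings no volume worth counting |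
| time |  |  |  |  | 2.0 h | 2.0 h | 2.0 h | 2.0 h | 2.0 h |

| run | time / h | target / % | starting material / % |
|---|---|---|---|
| west | 0.500 | 3.1 | 96.9 |
| west | 1.00 | 4.1 | 96.0 |
| west | 2.00 | 5.8 | 94.6 |
| west | 3.00 | 6.9 | 93.0 |
| west | 4.00 | 8.8 | 92.3 |
| north | 0.133 | 4.2 | 95.7 |
| north | 0.333 | 7.2 | 92.9 |
| north | 0.667 | 11.9 | 88.0 |
| north | 1.00 | 15.7 | 84.0 |
| north | 1.33 | 19.4 | 80.7 |
| north | 2.00 | 24.5 | 76.0 |
| north | 2.50 | 28.2 | 72.0 |
| east | 0.250 | 2.5 | 97.5 |
| east | 0.667 | 3.4 | 97.1 |
| east | 1.33 | 4.4 | 95.4 |
| east | 2.00 | 5.6 | 94.5 |
| east | 3.00 | 6.8 | 93.5 |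
| east | 4.00 | 8.1 | 92.3 |
| east | 5.00 | 9.3 | 91.0 |
| north-east | 0.200 | 5.4 | 94.9 |
| north-east | 0.667 | 11.0 | 88.9 |
| north-east | 1.00 | 14.3 | 85.5 |
| north-east | 1.50 | 18.5 | 81.4 |
| north-east | 2.50 | 23.7 | 76.7 |

(readings scatter by 0.3 percentage points)

- the numbers in the tables scatter by 0.3 percentage points (one standard deviation)

- the flask that comes out highest in amount of target, in percent of the starting material charged, or "all alike" when all lie within 1.5 percentage points (alder / ash / oak / elm / birch / all alike)
- target at the end, in percent of the starting material charged, alder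
- target at the end, in percent of the starting material charged, ash
- target at the end, in percent of the starting material charged, oak
- target at the end, in percent of the starting material charged, elm
- target at the end, in percent of the starting material charged, birch

Counts add along a run if the percent curves ignore the charge (pseudo-first-order behaviour), and at 2.00 h west at 0.10 M reads 5.8% while east at 0.15 M reads 5.6%. The times form a ladder. The quick addition takes 8.0 min. The early burst comes next: the later west line, 0.0168 h⁻¹, allows 0.420% by 0.250 h, but east reads more, 2.5%. Then come the slow addition, 80 min, and the run, 2.0 h. The north line gives an early slope of 0.144 h⁻¹, but the slope does not last: from 1.00 h to 2.50 h the same run gives less, 0.107 h⁻¹. The reciprocal of the early slope, 6.94 h, is longer than the run; it is a time scale, not a time at which one turnover is reached.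

For elm, the west reading at 1.00 h stands in for the cold hold, a warmer but shorter stay, and gives 0.0419. The hot stretch adds the early north slope times 40.0 min, so elm has the turnover count 0.138, or 12.9%. Ash is the north count at 2.00 h less the 4.00 min that its portions lose on average: 23.8%. Oak's portions see on average 1.33 h: 17.5%. The earlier runs hold third substrate at 0.20 M from the start, so alder stays uncounted and birch is taken as elm; among the counted flasks ash stands highest.

The forecast names alder, with 21% for alder, 20.5% for ash, 15% for oak, 12.5% for elm and 12% for birch, lower than this count for ash, and says of third substrate “its order was never tested, so I assume little effect”.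

The simulation gives alder highest: alder 25.5%, ash 21.5%, oak 15.0%, elm 12.3%, birch 13.3%.

    starting material + reagent → target (k = 0.169 M⁻¹ min⁻¹, Ea = 93.0 kJ mol⁻¹)
    second substrate + reagent → second product (k = 0.0715 M⁻¹ min⁻¹, Ea = 79.0 kJ mol⁻¹)
    third substrate + reagent → third product (k = 0.255 M⁻¹ min⁻¹, Ea = 72.0 kJ mol⁻¹)
    reagent ⇌ dormant form (K = 3.20, k = 0.506 min⁻¹, Ea = 94.0 kJ mol⁻¹, ΔH = −84.0 kJ mol⁻¹)
    2 third substrate → self-condensation product (k = 0.163 M⁻¹ min⁻¹, Ea = 83.0 kJ mol⁻¹)
    (constants at 90 °C)

Elm's result is a count of 0.131 against the reckoned 0.138. At 0.781 h in elm, reagent has a half-life of 1.5 h by the third-substrate step and 4.2 h by the target step, so third substrate takes reagent faster than starting material does. For the neighbour of elm with second substrate at 0.17 M, the north-east line, 0.124 h⁻¹ at 0.20 M, gives a count of 0.124, or 11.7%. That neighbour computes to 12.0%.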